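**Plan**
- Final cut: the C14'–C15' sp2–sp2 bond (carotenoid numbering, primed = acetylenic half). The central triene C13(Me)=C14–C15=C15'–C14'=C13'(Me) is locally symmetric, so both halves can end as the same (E)-2-methylvinyl iodide (C14–I and C14'–I), stitched by a trans-vinylene (C15=C15') carrying Sn at one end and B at the other.
- Forward, in one flask: Stille coupling of fragment B iodide 20 with 23 (C14–C15) gives the C21 pentaenylboronate 24, which is then joined to fragment A iodide 12 by Suzuki–Miyaura coupling (C14'–C15'); desilylation ends the route.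
- Earlier cuts: C11=C12 and C11'=C12' (one HWE reagent, 11), C6'–C7' (Sonogashira) and C6–C7 (acetylide addition); the same C5 enynol 4 supplies C7–C11 of both halves.
- Both six-membered rings are the carbocycle of (4R,6R)-actinol 1; no ring is formed.
- Stereochemistry: C3' (R) and C3 (S) are the actinol carbinol centre; C5 (S) from Rubottom oxidation cis to OTBS; C6 (S) from axial acetylide addition; 7E from hydroxyl-directed alkyne reduction; the other E-alkenes from 4, 11, 23 and the HWE steps.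

Key step: step 16

Assumption: (4R,6R)-4-hydroxy-2,2,6-trimethylcyclohexan-1-one (actinol, an industrial zeaxanthin intermediate) is taken as a purchasable enantiopure ketone and is the only source of chirality. TBS = tert-butyldimethylsilyl, Bpin = 4,4,5,5-tetramethyl-1,3,2-dioxaborolan-2-yl.

Step 1
Reactants: 1 (4R,6R)-4-hydroxy-2,2,6-trimethylcyclohexan-1-one
Product: 2 (4R,6R)-4-(TBS-oxy)-2,2,6-trimethylcyclohexan-1-one
Conditions: TBSCl, imidazole, DMF, rt
Reagents that add atoms: tert-butyldimethylsilyl chloride, CC(C)(C)[Si](C)(C)Cl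
Why: Imidazole-promoted silylation of the secondary alcohol should proceed without touching the ketone or either stereocentre.

Step 2
Reactants: 2 (4R,6R)-4-(TBS-oxy)-2,2,6-trimethylcyclohexan-1-one
Product: 3 (4R)-4-(TBS-oxy)-2,6,6-trimethylcyclohex-1-en-1-yl trifluoromethanesulfonate
Conditions: LiN(iPr)2, THF, −78 to 0 °C; PhNTf2, −78 °C to rt
Reagents that add atoms: N-phenylbis(trifluoromethanesulfonimide), O=S(=O)(N(c1ccccc1)S(=O)(=O)C(F)(F)F)C(F)(F)F
Why: Enolisation is possible only at C6 (C2 is quaternary), so O-triflation of the enolate (enol triflate formation) should give one regioisomer, erasing the C6 centre on purpose and keeping C4.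

Step 3
Reactants: 3 enol triflate; 4 (2E)-3-methylpent-2-en-4-yn-1-ol
Product: 5 (2E)-5-[(4R)-4-(TBS-oxy)-2,6,6-trimethylcyclohex-1-en-1-yl]-3-methylpent-2-en-4-yn-1-ol
Conditions: Pd(PPh3)4 (5 mol %), CuI (10 mol %), Et3N, DMF, 50 °C
Reagents that add atoms: none
Why: Sonogashira coupling of the hindered enol triflate with the terminal alkyne should form the C6'–C7' bond and leave the E-alkene, the free primary alcohol and the silyl ether untouched.

Step 4
Reactants: 5 C15 enynol
Product: 6 (2E)-5-[(4R)-4-(TBS-oxy)-2,6,6-trimethylcyclohex-1-en-1-yl]-3-methylpent-2-en-4-ynal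
Conditions: MnO2, CH2Cl2, rt
Reagents that add atoms: none
Why: MnO2 oxidation is selective for the primary allylic alcohol and should not affect the alkyne, the alkene geometry or the silyl ether.

Step 5
Reactants: 7 prop-2-yn-1-ol
Product: 9 (2E)-3-iodo-2-methylprop-2-en-1-ol, via alkenylalane 8 (not isolated)
Conditions: AlMe3 (3 equiv), Cp2ZrCl2 (0.25 equiv), CH2Cl2, 0 °C to rt; then I2, THF, −30 to 0 °C
Reagents that add atoms: trimethylaluminium, C[Al](C)C; iodine, II
Why: Negishi zirconium-catalysed carboalumination adds Me and Al syn across the terminal alkyne with Me on the internal carbon, and iodinolysis of the C–Al bond with retention should give the E-iodoalkene.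

Step 6
Reactants: 9 (2E)-3-iodo-2-methylprop-2-en-1-ol
Product: 10 (1E)-3-bromo-1-iodo-2-methylprop-1-ene
Conditions: CBr4, PPh3, CH2Cl2, 0 °C
Reagents that add atoms: tetrabromomethane, BrC(Br)(Br)Br
Why: Appel bromination of the allylic alcohol is neutral and should preserve the vinyl iodide and its geometry.

Step 7
Reactants: 10 (1E)-3-bromo-1-iodo-2-methylprop-1-ene
Product: 11 diethyl [(2E)-3-iodo-2-methylprop-2-en-1-yl]phosphonate
Conditions: P(OEt)3 (neat), 110 °C
Reagents that add atoms: triethyl phosphite, CCOP(OCC)OCC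
Why: Michaelis–Arbuzov reaction takes place at the allylic bromide only, since a vinyl iodide is inert to phosphite without a metal catalyst.

Step 8
Reactants: 6 C15 enynal; 11 iodoallyl phosphonate
Product: 12 fragment A iodide, tert-butyl{[(1R)-4-[(3E,5E,7E)-8-iodo-3,7-dimethylocta-3,5,7-trien-1-yn-1-yl]-3,5,5-trimethylcyclohex-3-en-1-yl]oxy}dimethylsilane
Conditions: 11, NaN(SiMe3)2, THF, −78 °C; then 6, −78 to 0 °C
Reagents that add atoms: none
Why: Horner–Wadsworth–Emmons olefination of the enal with the allylic phosphonate anion should form C11'=C12' E-selectively, while the preformed C13'=C14' iodoalkene keeps its E geometry.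

Step 9
Reactants: 2 (4R,6R)-4-(TBS-oxy)-2,2,6-trimethylcyclohexan-1-one
Product: 13 tert-butyldimethyl{[(1R)-3,5,5-trimethyl-4-(trimethylsilyloxy)cyclohex-3-en-1-yl]oxy}silane
Conditions: LiN(iPr)2, THF, −78 to 0 °C; Me3SiCl, −78 °C to rt
Reagents that add atoms: chlorotrimethylsilane, C[Si](C)(C)Cl
Why: The same single enolate as in step 2 is O-silylated, giving the only possible silyl enol ether.

Step 10
Reactants: 13 silyl enol ether
Product: 16 (2S,4S)-4-(TBS-oxy)-2-hydroxy-2,6,6-trimethylcyclohexan-1-one, via silyloxy epoxide 14 (not isolated), via silyloxy ketone 15 (not isolated)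
Conditions: mCPBA, CH2Cl2, −20 to 0 °C; then citric acid, MeOH, rt
Reagents that add atoms: 3-chloroperoxybenzoic acid, OOC(=O)c1cccc(Cl)c1
Why: In this Rubottom oxidation the peracid should attack the enol ether on the face opposite the pseudoaxial methyl of the gem-dimethyl carbon, which is the face cis to the equatorial OTBS group, and 1,4-silyl shift followed by mild methanolysis then gives the tertiary ketol with the new carbinol centre (S, future C5) cis to OTBS.

Step 11
Reactants: 16 ketol; 4 (2E)-3-methylpent-2-en-4-yn-1-ol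
Product: 17 (1R,2S,4S)-4-(TBS-oxy)-1-[(3E)-5-hydroxy-3-methylpent-3-en-1-yn-1-yl]-2,6,6-trimethylcyclohexane-1,2-diol
Conditions: 4 (3.2 equiv), n-BuLi (6.4 equiv), THF, −78 to 0 °C; then 16, −78 °C to rt; H2O
Reagents that add atoms: none
Why: The lithium acetylide of 4 adds to the non-enolisable ketone; in the chair with equatorial OTBS and OH the two flanking methyl groups on one face are axial, so the slim sp nucleophile should attack axially from the other face, placing the alkynyl group cis to the 2-OH and 4-OTBS and the new OH trans to the 2-OH (future C6).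

Step 12
Reactants: 17 acetylenic triol
Product: 18 (1S,2S,4S)-4-(TBS-oxy)-1-[(1E,3E)-5-hydroxy-3-methylpenta-1,3-dien-1-yl]-2,6,6-trimethylcyclohexane-1,2-diol
Conditions: NaAlH2(OCH2CH2OMe)2, THF, 0 °C to rt; aq. potassium sodium tartrate
Reagents that add atoms: none
Why: Hydroxyl-directed trans-hydroalumination of the propargylic alkoxide and protonolysis should give the 7E alkene only, so the alkyne served as a temporary higher oxidation level of C7=C8 and the silyl ether and 9E alkene are unaffected.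

Step 13
Reactants: 18 dienyl tetraol monosilyl ether
Product: 19 (2E,4E)-5-[(1S,2S,4S)-4-(TBS-oxy)-1,2-dihydroxy-2,6,6-trimethylcyclohexyl]-3-methylpenta-2,4-dienal
Conditions: MnO2, CH2Cl2, rt
Reagents that add atoms: none
Why: MnO2 oxidises only the primary allylic alcohol, since the two tertiary alcohols cannot be oxidised and the silyl ether is inert.

Step 14
Reactants: 19 dienal; 11 iodoallyl phosphonate
Product: 20 fragment B iodide, (1S,2S,4S)-4-(TBS-oxy)-1-[(1E,3E,5E,7E)-8-iodo-3,7-dimethylocta-1,3,5,7-tetraen-1-yl]-2,6,6-trimethylcyclohexane-1,2-diol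
Conditions: 11 (3.5 equiv), NaN(SiMe3)2 (3.3 equiv), THF, −78 °C; then 19, −78 to 0 °C
Reagents that add atoms: none
Why: The same Horner–Wadsworth–Emmons olefination as in step 8 should form C11=C12 E-selectively, the excess anion covering reversible proton transfer from the two hindered tertiary alcohols.

Step 15
Reactants: 21 (E)-1,2-bis(tributylstannyl)ethene
Product: 23 tributyl[(E)-2-(Bpin)ethenyl]stannane, via stannylvinyllithium 22 (not isolated)
Conditions: n-BuLi (1.0 equiv), THF, −78 °C; 2-isopropoxy-4,4,5,5-tetramethyl-1,3,2-dioxaborolane, −78 °C to rt; HCl in Et2O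
Reagents that add atoms: 2-isopropoxy-4,4,5,5-tetramethyl-1,3,2-dioxaborolane, CC(C)OB1OC(C)(C)C(C)(C)O1
Why: Tin–lithium exchange of one stannyl group proceeds with retention of alkene geometry, and borylation of the vinyllithium then gives the trans-vinylene with two different metals.

Step 16
Reactants: 20 fragment B iodide; 23 stannyl vinylboronate; 12 fragment A iodide
Product: 25 bis-TBS ether of the target (both secondary hydroxyls silylated), via pentaenylboronate 24 (not isolated)
Conditions: 20, 23 (1.0 equiv), Pd2(dba)3 (5 mol %), AsPh3 (20 mol %), DMF, rt, dark; then 12 (0.95 equiv), Pd(PPh3)4 (5 mol %), 3 M aq. KOH, THF, rt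
Reagents that add atoms: none
Why: Zerovalent palladium inserts into the C14–I bond of 20, the C–Sn end of 23 transmetalates and reductive elimination gives pentaenylboronate 24; hydroxide then activates the Bpin group and a second cycle (oxidative addition of 12, boron-to-palladium transmetalation, reductive elimination) forms the C14'–C15' bond and completes the C40 chain. The closest known reaction type is the one-pot Stille/Suzuki–Miyaura assembly of polyenes from alkenes that carry tin and boron together. No ring is closed and no stereocentre is formed, and every alkene geometry is carried through because both transmetalations and reductive eliminations are stereoretentive. The step needs chemoselectivity for tin over boron in the first stage, secured by the neutral Bpin group, which does not transmetalate without base, and cross- over homo-coupling in the second, secured by consuming 23 completely before 12 and base are added. The C7'≡C8' alkyne, the two free tertiary alcohols and the silyl ethers are inert under both sets of conditions.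

Step 17
Reactants: 25 bis-TBS ether of the target
Product: 26 (3S,5S,6S,3'R)-7',8'-didehydro-5,6-dihydro-β,β-carotene-3,5,6,3'-tetrol (target)
Conditions: Bu4NF, THF, 0 °C to rt, dark
Reagents that add atoms: none
Why: Fluoride cleaves both secondary silyl ethers, and no stereocentre or alkene is involved.

**Compound list**
1 | (4R,6R)-4-hydroxy-2,2,6-trimethylcyclohexan-1-one | CC1(C)C[C@H](O)C[C@@H](C)C1=O | starting material
2 | (4R,6R)-4-(TBS-oxy)-2,2,6-trimethylcyclohexan-1-one | CC1(C)C[C@H](O[Si](C)(C)C(C)(C)C)C[C@@H](C)C1=O | intermediate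
3 | (4R)-4-(TBS-oxy)-2,6,6-trimethylcyclohex-1-en-1-yl trifluoromethanesulfonate | CC1=C(OS(=O)(=O)C(F)(F)F)C(C)(C)C[C@H](O[Si](C)(C)C(C)(C)C)C1 | intermediate
4 | (2E)-3-methylpent-2-en-4-yn-1-ol | C#C/C(C)=C/CO | starting material
5 | (2E)-5-[(4R)-4-(TBS-oxy)-2,6,6-trimethylcyclohex-1-en-1-yl]-3-methylpent-2-en-4-yn-1-ol | CC1=C(C#C/C(C)=C/CO)C(C)(C)C[C@H](O[Si](C)(C)C(C)(C)C)C1 | intermediate
6 | (2E)-5-[(4R)-4-(TBS-oxy)-2,6,6-trimethylcyclohex-1-en-1-yl]-3-methylpent-2-en-4-ynal | CC1=C(C#C/C(C)=C/C=O)C(C)(C)C[C@H](O[Si](C)(C)C(C)(C)C)C1 | intermediate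
7 | prop-2-yn-1-ol | C#CCO | starting material
8 | (E)-alkenylalane, dimethylaluminium alkoxide of (2E)-3-(dimethylalumanyl)-2-methylprop-2-en-1-ol | C[Al](C)OC/C(C)=C/[Al](C)C | intermediate
9 | (2E)-3-iodo-2-methylprop-2-en-1-ol | OC/C(C)=C/I | intermediate
10 | (1E)-3-bromo-1-iodo-2-methylprop-1-ene | BrC/C(C)=C/I | intermediate
11 | diethyl [(2E)-3-iodo-2-methylprop-2-en-1-yl]phosphonate | CCOP(=O)(OCC)C/C(C)=C/I | intermediate
12 | fragment A iodide, tert-butyl{[(1R)-4-[(3E,5E,7E)-8-iodo-3,7-dimethylocta-3,5,7-trien-1-yn-1-yl]-3,5,5-trimethylcyclohex-3-en-1-yl]oxy}dimethylsilane | CC1=C(C#C/C(C)=C/C=C/C(C)=C/I)C(C)(C)C[C@H](O[Si](C)(C)C(C)(C)C)C1 | intermediate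
13 | tert-butyldimethyl{[(1R)-3,5,5-trimethyl-4-(trimethylsilyloxy)cyclohex-3-en-1-yl]oxy}silane | CC1=C(O[Si](C)(C)C)C(C)(C)C[C@H](O[Si](C)(C)C(C)(C)C)C1 | intermediate
14 | silyloxy epoxide of 13, oxirane oxygen cis to the OTBS group, trimethylsilyloxy on the oxirane carbon next to the gem-dimethyl carbon | C[C@@]12O[C@]1(O[Si](C)(C)C)C(C)(C)C[C@H](O[Si](C)(C)C(C)(C)C)C2 | intermediate
15 | (2S,4S)-4-(TBS-oxy)-2,6,6-trimethyl-2-(trimethylsilyloxy)cyclohexan-1-one | C[C@]1(O[Si](C)(C)C)C[C@@H](O[Si](C)(C)C(C)(C)C)CC(C)(C)C1=O | intermediate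
16 | (2S,4S)-4-(TBS-oxy)-2-hydroxy-2,6,6-trimethylcyclohexan-1-one | C[C@]1(O)C[C@@H](O[Si](C)(C)C(C)(C)C)CC(C)(C)C1=O | intermediate
17 | (1R,2S,4S)-4-(TBS-oxy)-1-[(3E)-5-hydroxy-3-methylpent-3-en-1-yn-1-yl]-2,6,6-trimethylcyclohexane-1,2-diol | OC/C=C(C)/C#C[C@]1(O)C(C)(C)C[C@H](O[Si](C)(C)C(C)(C)C)C[C@]1(C)O | intermediate
18 | (1S,2S,4S)-4-(TBS-oxy)-1-[(1E,3E)-5-hydroxy-3-methylpenta-1,3-dien-1-yl]-2,6,6-trimethylcyclohexane-1,2-diol | OC/C=C(C)/C=C/[C@]1(O)C(C)(C)C[C@H](O[Si](C)(C)C(C)(C)C)C[C@]1(C)O | intermediate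
19 | (2E,4E)-5-[(1S,2S,4S)-4-(TBS-oxy)-1,2-dihydroxy-2,6,6-trimethylcyclohexyl]-3-methylpenta-2,4-dienal | O=C/C=C(C)/C=C/[C@]1(O)C(C)(C)C[C@H](O[Si](C)(C)C(C)(C)C)C[C@]1(C)O | intermediate
20 | fragment B iodide, (1S,2S,4S)-4-(TBS-oxy)-1-[(1E,3E,5E,7E)-8-iodo-3,7-dimethylocta-1,3,5,7-tetraen-1-yl]-2,6,6-trimethylcyclohexane-1,2-diol | I/C=C(C)/C=C/C=C(C)/C=C/[C@]1(O)C(C)(C)C[C@H](O[Si](C)(C)C(C)(C)C)C[C@]1(C)O | intermediate
21 | (E)-1,2-bis(tributylstannyl)ethene | CCCC[Sn](CCCC)(CCCC)/C=C/[Sn](CCCC)(CCCC)CCCC | starting material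
22 | [(E)-2-(tributylstannyl)ethenyl]lithium | [Li]/C=C/[Sn](CCCC)(CCCC)CCCC | intermediate
23 | tributyl[(E)-2-(4,4,5,5-tetramethyl-1,3,2-dioxaborolan-2-yl)ethenyl]stannane | CCCC[Sn](CCCC)(CCCC)/C=C/B1OC(C)(C)C(C)(C)O1 | intermediate
24 | C21 pentaenylboronate, (1S,2S,4S)-4-(TBS-oxy)-1-[(1E,3E,5E,7E,9E)-3,7-dimethyl-10-(Bpin)deca-1,3,5,7,9-pentaen-1-yl]-2,6,6-trimethylcyclohexane-1,2-diol | CC1(C)OB(/C=C/C=C(C)/C=C/C=C(C)/C=C/[C@]2(O)C(C)(C)C[C@H](O[Si](C)(C)C(C)(C)C)C[C@]2(C)O)OC1(C)C | intermediate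
25 | 3,3'-bis-O-TBS ether of the target, all-E, (3S,5S,6S,3'R) | CC1=C(C#C/C(C)=C/C=C/C(C)=C/C=C/C=C(C)/C=C/C=C(C)/C=C/[C@]2(O)C(C)(C)C[C@H](O[Si](C)(C)C(C)(C)C)C[C@]2(C)O)C(C)(C)C[C@H](O[Si](C)(C)C(C)(C)C)C1 | intermediate
26 | (3S,5S,6S,3'R)-7',8'-didehydro-5,6-dihydro-β,β-carotene-3,5,6,3'-tetrol | CC1=C(C#C/C(C)=C/C=C/C(C)=C/C=C/C=C(C)/C=C/C=C(C)/C=C/[C@]2(O)C(C)(C)C[C@H](O)C[C@]2(C)O)C(C)(C)C[C@H](O)C1 | target

**Totals**
Total step count: 17. Longest linear sequence: 9 steps (1, 9, 10, 11, 12, 13, 14, 16, 17).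

**Steps most likely to fail**

Step 16. The one-flask sequence may suffer from premature transmetalation at boron in the first stage (double coupling), from statistical scrambling into homo-dimers if unreacted 23 meets 12, or from protodeboronation and E/Z isomerisation of the pentaenylboronate. Fallback, from 20 back to 25: Stille coupling of 20 with an excess of commercial 21 (PdCl2(MeCN)2, DMF, rt) should give the isolable C21 pentaenylstannane F1, which can be purified. A separate Stille coupling of F1 with 12 (Pd2(dba)3, AsPh3, DMF, rt) then forms the same C14'–C15' bond and returns to 25.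

Step 10. Facial selectivity of the enol ether epoxidation may be insufficient (attack trans to OTBS), and the acid released may cause silyl loss or ketol rearrangement. Fallback, from 3 back to 16, with the new oxygen placed by reagent control:
- Palladium-catalysed methoxycarbonylation of 3 (Pd(OAc)2, PPh3, CO, MeOH, Et3N, DMF) gives the methyl ester F2.
- Reduction with (iBu)2AlH gives the allylic alcohol F3.
- Sharpless epoxidation (Ti(OiPr)4, L-(+)-diethyl tartrate, tBuOOH, CH2Cl2, −20 °C), matched with the ring bias, gives the syn-epoxy alcohol F4 with the oxirane oxygen cis to OTBS.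
- Dess–Martin oxidation gives the epoxy aldehyde F5.
- Wharton transposition (N2H4·H2O, AcOH, MeOH) opens the oxirane without breaking the C–O bond of the future C5 and gives the tertiary allylic alcohol F6 with an exocyclic methylene group.
- Ozonolysis (O3, CH2Cl2/MeOH, −78 °C; Me2S) gives 16.

Step 11. Addition of the bulky, poorly soluble dilithiated enynol to the doubly neopentyl ketone may be slow, allowing ketol rearrangement of the α-alkoxide or erosion of facial selectivity. Fallback, from 16 back to 17, with the side chain brought in as two pieces: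
- CeCl3-promoted addition of the smallest acetylide, HC≡CMgBr (THF, −78 to 0 °C), gives the ethynyl carbinol F7; axial attack is most favoured for this nucleophile.
- Sonogashira coupling of F7 (Pd(PPh3)4, CuI, Et3N, DMF, rt) with ethyl (2E)-3-(trifluoromethylsulfonyloxy)but-2-enoate F8, made from ethyl acetoacetate with Tf2O and aqueous Me4NOH, gives the enynoate F9.
- Reduction of the ester with (iBu)2AlH (CH2Cl2, −78 °C) gives 17.

Further compounds
F1 | step 16 | C21 pentaenylstannane, tributyl[(1E,3E,5E,7E,9E)-10-[(1S,2S,4S)-4-(TBS-oxy)-1,2-dihydroxy-2,6,6-trimethylcyclohexyl]-4,8-dimethyldeca-1,3,5,7,9-pentaen-1-yl]stannane | CCCC[Sn](CCCC)(CCCC)/C=C/C=C(C)/C=C/C=C(C)/C=C/[C@]1(O)C(C)(C)C[C@H](O[Si](C)(C)C(C)(C)C)C[C@]1(C)O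
F2 | step 10 | methyl (4R)-4-(TBS-oxy)-2,6,6-trimethylcyclohex-1-ene-1-carboxylate | CC1=C(C(=O)OC)C(C)(C)C[C@H](O[Si](C)(C)C(C)(C)C)C1
F3 | step 10 | [(4R)-4-(TBS-oxy)-2,6,6-trimethylcyclohex-1-en-1-yl]methanol | CC1=C(CO)C(C)(C)C[C@H](O[Si](C)(C)C(C)(C)C)C1
F4 | step 10 | [(1S,2S,4S)-4-(TBS-oxy)-1,2-epoxy-2,6,6-trimethylcyclohexyl]methanol, oxirane oxygen cis to OTBS | C[C@@]12O[C@]1(CO)C(C)(C)C[C@H](O[Si](C)(C)C(C)(C)C)C2
F5 | step 10 | epoxy aldehyde from F4, 4-(TBS-oxy)-1,2-epoxy-2,6,6-trimethylcyclohexane-1-carbaldehyde, oxirane oxygen cis to OTBS | C[C@@]12O[C@]1(C=O)C(C)(C)C[C@H](O[Si](C)(C)C(C)(C)C)C2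
F6 | step 10 | (1S,5S)-5-(TBS-oxy)-1,3,3-trimethyl-2-methylidenecyclohexan-1-ol | C=C1C(C)(C)C[C@H](O[Si](C)(C)C(C)(C)C)C[C@]1(C)O
F7 | step 11 | (1R,2S,4S)-4-(TBS-oxy)-1-ethynyl-2,6,6-trimethylcyclohexane-1,2-diol | C#C[C@]1(O)C(C)(C)C[C@H](O[Si](C)(C)C(C)(C)C)C[C@]1(C)O
F8 | step 11 | ethyl (2E)-3-(trifluoromethylsulfonyloxy)but-2-enoate | CCOC(=O)/C=C(\C)OS(=O)(=O)C(F)(F)F
F9 | step 11 | ethyl (2E)-5-[(1R,2S,4S)-4-(TBS-oxy)-1,2-dihydroxy-2,6,6-trimethylcyclohexyl]-3-methylpent-2-en-4-ynoate | CCOC(=O)/C=C(C)/C#C[C@]1(O)C(C)(C)C[C@H](O[Si](C)(C)C(C)(C)C)C[C@]1(C)O
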